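**Retrosynthetic overview**

- The target is a CH2-bridged dimer with no stereocentre. In ring B, C2 sits between the C1 and C3 carbonyls, so ring B is a 3,3-dimethylindane-1,2-dione with one carbon inserted into its CO–CO bond, and C2–CH2–C2' is the backbone of a glutarate.
- Endgame: the C2 and C2' hydrogens come from C2–CO2Me (the esters are kept as blocking groups to the end), the C7 acetyl groups from Friedel–Crafts/Fries acylation, the phenols from methyl ethers.
- Key disconnection: C1–C2 and C2–C3 in both halves, giving two molecules of 5,7-dimethoxy-3,3-dimethylindane-1,2-dione and dimethyl 2,4-bis(diazo)pentanedioate; both rings B form by ring expansion in one step.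
- The dione comes from SeO2 oxidation of the indanone, whose five-membered ring is closed by Friedel–Crafts acylation of the Meldrum's acid adduct of the aryl Grignard reagent (ring A is bought).
- The bis(diazo) ester comes from twofold deacetylative diazo transfer on the formaldehyde bis-adduct of methyl acetoacetate.

Key step: step 6

Remark: the target is drawn as one of its enol tautomers. Ring B is numbered C1 (aryl ketone), C2, C3, C4 (CMe2), and the benzene ring A is C4a to C8a.

**Step 1**
Reactants: 1 1-bromo-3,5-dimethoxybenzene; 2 2,2-dimethyl-5-(propan-2-ylidene)-1,3-dioxane-4,6-dione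
Product: 4 5-[2-(3,5-dimethoxyphenyl)propan-2-yl]-2,2-dimethyl-1,3-dioxane-4,6-dione, via 3,5-dimethoxyphenylmagnesium bromide 3 (not isolated)
Conditions: Mg, I2 (cat), THF, reflux; then 2, THF, 0 °C to rt; aq HCl
Reagents that add atoms: none
Why: Conjugate addition of an aryl Grignard reagent to the doubly activated alkylidene Meldrum's acid should form the benzylic quaternary carbon directly, the acidic adduct being protected as its enolate until work-up.

**Step 2**
Reactants: 4 5-[2-(3,5-dimethoxyphenyl)propan-2-yl]-2,2-dimethyl-1,3-dioxane-4,6-dione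
Product: 6 5,7-dimethoxy-3,3-dimethylindan-1-one, via 5,7-dimethoxy-3,3-dimethyl-1-oxoindane-2-carboxylic acid 5 (not isolated)
Conditions: Sc(OTf)3 (10 mol %), MeNO2, 100 °C
Reagents that add atoms: none
Why: Lewis acid-catalysed intramolecular Friedel–Crafts acylation by the Meldrum's acid unit should close the five-membered ring at either of the two equivalent positions ortho to the side chain, each ortho and para to a methoxy group, with loss of acetone and then CO2.

**Step 3**
Reactants: 6 5,7-dimethoxy-3,3-dimethylindan-1-one
Product: 7 5,7-dimethoxy-3,3-dimethylindane-1,2-dione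
Conditions: SeO2, 1,4-dioxane/H2O, reflux
Reagents that add atoms: selenium dioxide, O=[Se]=O
Why: Riley oxidation should convert the only enolisable methylene (C2) into a ketone, and the quaternary C3 rules out further oxidation to a trione.

**Step 4**
Reactants: 8 methyl acetoacetate (2 equiv); 9 formaldehyde (37 % aqueous)
Product: 11 dimethyl 2,4-diacetylpentanedioate, via methyl 2-methylidene-3-oxobutanoate 10 (not isolated)
Conditions: piperidine (cat), neat, 0 °C to rt
Reagents that add atoms: none
Why: Knoevenagel condensation followed by Michael addition of a second acetoacetate should give the bis-adduct as a mixture of diastereomers and enol forms (both centres are destroyed in step 5), and the cold, weakly basic conditions should hold back aldol cyclisation.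

**Step 5**
Reactants: 11 dimethyl 2,4-diacetylpentanedioate
Product: 13 dimethyl 2,4-bis(diazo)pentanedioate, via dimethyl 2-acetyl-4-diazopentanedioate 12 (not isolated)
Conditions: p-ABSA (2.4 equiv), DBU, MeCN, 0 °C to rt; product kept cold in solution and used at once
Reagents that add atoms: 4-acetamidobenzenesulfonyl azide (p-ABSA), CC(=O)Nc1ccc(cc1)S(=O)(=O)N=[N+]=[N-]
Why: Deacylative Regitz diazo transfer is the standard route to α-alkyl-α-diazo esters, each acetoacetate enolate attacking the sulfonyl azide and the adduct collapsing with transfer of the acetyl group to the sulfonamide nitrogen.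

**Step 6**
Reactants: 7 5,7-dimethoxy-3,3-dimethylindane-1,2-dione (2.3 equiv); 13 dimethyl 2,4-bis(diazo)pentanedioate
Product: 15 dimethyl 2,2'-methylenebis(6,8-dimethoxy-4,4-dimethyl-1,3-dioxo-1,2,3,4-tetrahydronaphthalene-2-carboxylate), via methyl 2-(2-diazo-3-methoxy-3-oxopropyl)-6,8-dimethoxy-4,4-dimethyl-1,3-dioxo-1,2,3,4-tetrahydronaphthalene-2-carboxylate 14 (not isolated)
Conditions: Sc(OTf)3 (20 mol %), 4 Å molecular sieves, CH2Cl2, −78 to 0 °C, slow addition of 13 to 7
Reagents that add atoms: none
Why: Proposed new method: Sc(OTf)3 chelates the two adjacent carbonyls of 7, a diazo carbon of 13 adds to the non-conjugated C2 ketone, and the scandium alkoxide drives a 1,2-shift of the C1 acyl carbon onto the diazonium carbon with loss of N2; the same events at the second diazo group of 14 complete the three-component coupling. The closest known reactions are the Sc(OTf)3-catalysed one-carbon ring expansion of cycloalkanones with α-alkyl-α-diazo esters and the homologation of 1,2-diketones to 1,3-diketones with diazoalkanes, but a twofold insertion of a bis(diazo) ester into the CO–CO bond of an indane-1,2-dione is without precedent. Neither ring B is closed by a cyclisation: each arises from the five-membered ring of 7 by ring expansion, the inserted carbon becoming C2 with new C2–C3 and C1–C2 bonds. The quaternary centres C2 and C2' form without control as a mixture of meso and racemic diastereomers, which is harmless because both become sp2 in step 9. The step needs attack at C2 and not at C1, which the ortho and para methoxy groups should secure by making the C1 aryl ketone a doubly vinylogous ester (an adduct at C1 would be expected to shift the electron-rich aryl group, as in ring expansions of isatins), and it needs migration of the acyl carbon and not of the quaternary benzylic carbon, which should follow from the migratory aptitude of acyl groups in such shifts and from the bulk of the CMe2 terminus. The ester keeps C2 non-enolisable, so the product cannot tautomerise or react again at C2, and slow addition of 13 to an excess of 7 at low temperature should keep the bimolecular addition ahead of decomposition of the diazo groups.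

**Step 7**
Reactants: 15 dimethyl 2,2'-methylenebis(6,8-dimethoxy-4,4-dimethyl-1,3-dioxo-1,2,3,4-tetrahydronaphthalene-2-carboxylate)
Product: 16 dimethyl 2,2'-methylenebis(6,8-dihydroxy-4,4-dimethyl-1,3-dioxo-1,2,3,4-tetrahydronaphthalene-2-carboxylate)
Conditions: BBr3 (excess), CH2Cl2, −78 to 0 °C; then ice/H2O
Reagents that add atoms: none
Why: BBr3 cleavage of aryl methyl ethers should be much faster than attack on the two aliphatic methyl esters at or below 0 °C, and with C2 still quaternary there is no enol that could cyclodehydrate across the CH2 bridge to a pyran under the acidic conditions.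

**Step 8**
Reactants: 16 dimethyl 2,2'-methylenebis(6,8-dihydroxy-4,4-dimethyl-1,3-dioxo-1,2,3,4-tetrahydronaphthalene-2-carboxylate)
Product: 17 dimethyl 2,2'-methylenebis(7-acetyl-6,8-dihydroxy-4,4-dimethyl-1,3-dioxo-1,2,3,4-tetrahydronaphthalene-2-carboxylate)
Conditions: Ac2O, BF3·OEt2, AcOH, 70 °C; then aq MeOH, 50 °C
Reagents that add atoms: acetic anhydride, CC(=O)OC(C)=O
Why: BF3-mediated O-acetylation and Fries rearrangement (Friedel–Crafts C-acylation of a resorcinol) should place the acetyl group at C7, which is ortho to both hydroxyl groups and gives a chelated ketone, whereas C5 is shielded by the peri gem-dimethyl group and C2 is blocked by its ester.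

**Step 9**
Reactants: 17 dimethyl 2,2'-methylenebis(7-acetyl-6,8-dihydroxy-4,4-dimethyl-1,3-dioxo-1,2,3,4-tetrahydronaphthalene-2-carboxylate)
Product: 18 2,2'-methylenebis(7-acetyl-3,6,8-trihydroxy-4,4-dimethylnaphthalen-1(4H)-one) (target)
Conditions: LiCl, H2O, DMSO, 110 °C; then aq HCl
Reagents that add atoms: none
Why: Krapcho dealkoxycarbonylation should be easy here because chloride demethylates each ester and the carboxylate, flanked by two ketones, loses CO2 to a stabilised 1,3-dione enolate that is protonated to the enol, under neutral conditions that should spare the CH2 bridge.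

**Compound list**

1 | 1-bromo-3,5-dimethoxybenzene | COc1cc(Br)cc(OC)c1 | starting material
2 | 2,2-dimethyl-5-(propan-2-ylidene)-1,3-dioxane-4,6-dione (isopropylidene Meldrum's acid) | CC(C)=C1C(=O)OC(C)(C)OC1=O | starting material
3 | 3,5-dimethoxyphenylmagnesium bromide | COc1cc([Mg]Br)cc(OC)c1 | intermediate (not isolated)
4 | 5-[2-(3,5-dimethoxyphenyl)propan-2-yl]-2,2-dimethyl-1,3-dioxane-4,6-dione | COc1cc(cc(OC)c1)C(C)(C)C1C(=O)OC(C)(C)OC1=O | intermediate
5 | 5,7-dimethoxy-3,3-dimethyl-1-oxoindane-2-carboxylic acid (racemic) | COc1cc(OC)c2c(c1)C(C)(C)C(C(=O)O)C2=O | intermediate (not isolated)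
6 | 5,7-dimethoxy-3,3-dimethylindan-1-one | COc1cc(OC)c2c(c1)C(C)(C)CC2=O | intermediate
7 | 5,7-dimethoxy-3,3-dimethylindane-1,2-dione | COc1cc(OC)c2c(c1)C(C)(C)C(=O)C2=O | intermediate
8 | methyl acetoacetate | COC(=O)CC(C)=O | starting material
9 | formaldehyde | C=O | starting material
10 | methyl 2-methylidene-3-oxobutanoate | COC(=O)C(=C)C(C)=O | intermediate (not isolated)
11 | dimethyl 2,4-diacetylpentanedioate (mixture of meso and racemic forms) | COC(=O)C(CC(C(C)=O)C(=O)OC)C(C)=O | intermediate
12 | dimethyl 2-acetyl-4-diazopentanedioate (racemic) | COC(=O)C(=[N+]=[N-])CC(C(C)=O)C(=O)OC | intermediate (not isolated)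
13 | dimethyl 2,4-bis(diazo)pentanedioate | COC(=O)C(=[N+]=[N-])CC(=[N+]=[N-])C(=O)OC | intermediate
14 | methyl 2-(2-diazo-3-methoxy-3-oxopropyl)-6,8-dimethoxy-4,4-dimethyl-1,3-dioxo-1,2,3,4-tetrahydronaphthalene-2-carboxylate (racemic) | COC(=O)C(=[N+]=[N-])CC1(C(=O)OC)C(=O)c2c(OC)cc(OC)cc2C(C)(C)C1=O | intermediate (not isolated)
15 | dimethyl 2,2'-methylenebis(6,8-dimethoxy-4,4-dimethyl-1,3-dioxo-1,2,3,4-tetrahydronaphthalene-2-carboxylate) (mixture of meso and racemic forms) | COC(=O)C1(CC2(C(=O)OC)C(=O)c3c(OC)cc(OC)cc3C(C)(C)C2=O)C(=O)c2c(OC)cc(OC)cc2C(C)(C)C1=O | intermediate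
16 | dimethyl 2,2'-methylenebis(6,8-dihydroxy-4,4-dimethyl-1,3-dioxo-1,2,3,4-tetrahydronaphthalene-2-carboxylate) (mixture of meso and racemic forms) | COC(=O)C1(CC2(C(=O)OC)C(=O)c3c(O)cc(O)cc3C(C)(C)C2=O)C(=O)c2c(O)cc(O)cc2C(C)(C)C1=O | intermediate
17 | dimethyl 2,2'-methylenebis(7-acetyl-6,8-dihydroxy-4,4-dimethyl-1,3-dioxo-1,2,3,4-tetrahydronaphthalene-2-carboxylate) (mixture of meso and racemic forms) | COC(=O)C1(CC2(C(=O)OC)C(=O)c3c(O)c(C(C)=O)c(O)cc3C(C)(C)C2=O)C(=O)c2c(O)c(C(C)=O)c(O)cc2C(C)(C)C1=O | intermediate
18 | 2,2'-methylenebis(7-acetyl-3,6,8-trihydroxy-4,4-dimethylnaphthalen-1(4H)-one), no stereocentre | CC(=O)c1c(O)cc2c(c1O)C(=O)C(CC1=C(O)C(C)(C)c3cc(O)c(C(C)=O)c(O)c3C1=O)=C(O)C2(C)C | target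

**Step count**

Total: 9 steps. Longest linear sequence: 7 steps (steps 1, 2, 3, 6, 7, 8, 9). The diazo branch (steps 4 and 5) joins at step 6.

**Steps most likely to fail**

1. Step 6 (proposed new method). Several processes may defeat it:
   - migration of the quaternary benzylic carbon instead of the acyl carbon;
   - addition at C1 followed by aryl migration;
   - stalling after the first insertion, because the second diazo carbon is neopentyl-like and must attack a ketone next to CMe2;
   - loss of the diazo groups by elimination, or by coupling of the two diazo groups with each other.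

   Fallback (known reactions only), setting out from 1 and rejoining the route at 18. Pd-catalysed α-arylation of methyl isobutyrate with 1 (Pd(dba)2, P(t-Bu)3, LiNCy2, toluene, rt) should give methyl 2-(3,5-dimethoxyphenyl)-2-methylpropanoate F1. Crossed Claisen condensation with the lithium enolate of methyl acetate (LiN(i-Pr)2, THF, −78 °C to rt) gives methyl 4-(3,5-dimethoxyphenyl)-4-methyl-3-oxopentanoate F2. Intramolecular Friedel–Crafts acylation in P2O5/CH3SO3H closes ring B to 3-hydroxy-6,8-dimethoxy-4,4-dimethylnaphthalen-1(4H)-one F3. Knoevenagel–Michael coupling of two molecules of F3 with formaldehyde 9 (piperidine cat, aq EtOH, rt) gives 2,2'-methylenebis(3-hydroxy-6,8-dimethoxy-4,4-dimethylnaphthalen-1(4H)-one) F4. BBr3 then gives 2,2'-methylenebis(3,6,8-trihydroxy-4,4-dimethylnaphthalen-1(4H)-one) F5, and C7 acetylation with Ac2O/BF3·OEt2 leads to 18. This endgame lacks the C2 ester, so acid-promoted cyclodehydration across the bridge must be held back by the mildest workable conditions.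

2. Step 5. The bis(diazo) ester may be lost by intramolecular coupling of its two diazo groups to an aromatic pyrazole with loss of N2, 11 may undergo aldol cyclisation under DBU, or the second transfer may stay incomplete.

   Fallback, setting out from 11 and rejoining at 14; the two diazo groups never coexist in one molecule. Diazo transfer with one equivalent of p-ABSA gives 12, which is isolated here. Ring expansion of 7 with 12 under the conditions of step 6 gives methyl 2-[2-(methoxycarbonyl)-3-oxobutyl]-6,8-dimethoxy-4,4-dimethyl-1,3-dioxo-1,2,3,4-tetrahydronaphthalene-2-carboxylate F6. A second deacetylative diazo transfer (p-ABSA, DBU, MeCN, 0 °C) gives 14, which is then treated with the second equivalent of 7 and Sc(OTf)3 as in step 6.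

3. Step 8. The ketone-deactivated ring may stop at the O-acetate stage, acylation may go in part to C5, or the hot Lewis acid may strip a C2 ester and open the way to cyclodehydration.

   Fallback, setting out from 16 and rejoining at 17, replaces electrophilic acylation by halogenation and cross-coupling. Iodination between the two hydroxyl groups (NIS, MeCN, 0 °C) should give dimethyl 2,2'-methylenebis(6,8-dihydroxy-7-iodo-4,4-dimethyl-1,3-dioxo-1,2,3,4-tetrahydronaphthalene-2-carboxylate) F7. Stille coupling with tributyl(1-ethoxyvinyl)stannane (PdCl2(PPh3)2, 1,4-dioxane, 90 °C) gives dimethyl 2,2'-methylenebis[7-(1-ethoxyvinyl)-6,8-dihydroxy-4,4-dimethyl-1,3-dioxo-1,2,3,4-tetrahydronaphthalene-2-carboxylate] F8, and hydrolysis of the enol ethers with dilute aq HCl in THF gives 17.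

**Further compounds**

F1 | step 6 | methyl 2-(3,5-dimethoxyphenyl)-2-methylpropanoate | COC(=O)C(C)(C)c1cc(OC)cc(OC)c1
F2 | step 6 | methyl 4-(3,5-dimethoxyphenyl)-4-methyl-3-oxopentanoate | COC(=O)CC(=O)C(C)(C)c1cc(OC)cc(OC)c1
F3 | step 6 | 3-hydroxy-6,8-dimethoxy-4,4-dimethylnaphthalen-1(4H)-one | COc1cc(OC)c2c(c1)C(C)(C)C(O)=CC2=O
F4 | step 6 | 2,2'-methylenebis(3-hydroxy-6,8-dimethoxy-4,4-dimethylnaphthalen-1(4H)-one) | COc1cc(OC)c2c(c1)C(C)(C)C(O)=C(CC1=C(O)C(C)(C)c3cc(OC)cc(OC)c3C1=O)C2=O
F5 | step 6 | 2,2'-methylenebis(3,6,8-trihydroxy-4,4-dimethylnaphthalen-1(4H)-one) | Oc1cc(O)c2c(c1)C(C)(C)C(O)=C(CC1=C(O)C(C)(C)c3cc(O)cc(O)c3C1=O)C2=O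
F6 | step 5 | methyl 2-[2-(methoxycarbonyl)-3-oxobutyl]-6,8-dimethoxy-4,4-dimethyl-1,3-dioxo-1,2,3,4-tetrahydronaphthalene-2-carboxylate (mixture of diastereomers) | COC(=O)C(CC1(C(=O)OC)C(=O)c2c(OC)cc(OC)cc2C(C)(C)C1=O)C(C)=O
F7 | step 8 | dimethyl 2,2'-methylenebis(6,8-dihydroxy-7-iodo-4,4-dimethyl-1,3-dioxo-1,2,3,4-tetrahydronaphthalene-2-carboxylate) | COC(=O)C1(CC2(C(=O)OC)C(=O)c3c(O)c(I)c(O)cc3C(C)(C)C2=O)C(=O)c2c(O)c(I)c(O)cc2C(C)(C)C1=O
F8 | step 8 | dimethyl 2,2'-methylenebis[7-(1-ethoxyvinyl)-6,8-dihydroxy-4,4-dimethyl-1,3-dioxo-1,2,3,4-tetrahydronaphthalene-2-carboxylate] | CCOC(=C)c1c(O)cc2c(c1O)C(=O)C(CC1(C(=O)OC)C(=O)c3c(O)c(C(=C)OCC)c(O)cc3C(C)(C)C1=O)(C(=O)OC)C(=O)C2(C)C
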